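**Retrosynthetic overview**
1. Target 21 ⇒ acyclic alkylidene β-keto ester 18. Both O-heterocycles close in the last flask: pyranone ring C first (catalyst-controlled oxa-Michael addition, sets flavanone C2), then dihydrofuran ring D (acid-triggered benzylic cation capture, sets furan C2 trans to C3), with loss of the ester as CO2 and of all MOM groups.
2. 18 ⇒ Knoevenagel union of A-ring β-keto ester 6 with triaryl aldehyde 17.
3. 17 ⇒ bromo alcohol 15 (Br → CHO) ⇒ racemic α,α-diaryl ketone 14 by hydrogenative dynamic kinetic resolution (sets the diaryl-methine centre, the future furan C3).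
4. 14 ⇒ two Pd-catalysed α-arylations of 4'-(methoxymethoxy)acetophenone with the MOM ethers of 5-bromoresorcinol and 4,6-dibromoresorcinol.
5. 6 ⇒ 2,4,6-trihydroxyacetophenone by double C-prenylation, MOM protection and C-acylation. All benzene rings are bought.

Assumption: the carbinol configuration (C1) of 15–19 is immaterial because this centre is ionised and re-set in step 12; it is drawn as expected from step 9.

**Step 1**
Reactants: 1 2,4,6-trihydroxyacetophenone; 2 prenyl bromide (1-bromo-3-methylbut-2-ene)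
Product: 3 1-[2,4,6-trihydroxy-3,5-bis(3-methylbut-2-enyl)phenyl]ethanone
Conditions: 2 (2.2 equiv), 10% aq KOH, 0 °C → rt
Reagents that add atoms: none
Why: Base-mediated C-prenylation (Friedel–Crafts-type C-alkylation of the phloroglucinol phenoxide) at both free ring positions; modest yield is accepted for a one-step entry from cheap materials; no stereocentre.

**Step 2**
Reactants: 3 1-[2,4,6-trihydroxy-3,5-bis(3-methylbut-2-enyl)phenyl]ethanone
Product: 4 1-[2-hydroxy-4,6-bis(methoxymethoxy)-3,5-bis(3-methylbut-2-enyl)phenyl]ethanone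
Conditions: MOMCl (2.2 equiv), K2CO3, acetone, 0 °C → rt
Reagents that add atoms: chloromethyl methyl ether (MOMCl), COCCl
Why: Williamson O-alkylation; the carbonyl-chelated ortho-OH is the least reactive and stays free as the later ring-C nucleophile.

**Step 3**
Reactants: 4 1-[2-hydroxy-4,6-bis(methoxymethoxy)-3,5-bis(3-methylbut-2-enyl)phenyl]ethanone
Product: 6 tert-butyl 3-[2-hydroxy-4,6-bis(methoxymethoxy)-3,5-bis(3-methylbut-2-enyl)phenyl]-3-oxopropanoate, via dilithium enolate-phenoxide 5 (not isolated)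
Conditions: LiHMDS (3.1 equiv), THF, −78 °C; Boc2O (1.05 equiv), −78 → −20 °C; aq NH4Cl
Reagents that add atoms: di-tert-butyl dicarbonate, CC(C)(C)OC(=O)OC(=O)OC(C)(C)C
Why: Claisen-type C-acylation of the ketone enolate; the tert-butyl ester activates the later oxa-Michael acceptor and leaves as CO2 in step 12.

**Step 4**
Reactants: 7 4'-hydroxyacetophenone
Product: 8 1-[4-(methoxymethoxy)phenyl]ethanone
Conditions: MOMCl, K2CO3, acetone, rt
Reagents that add atoms: chloromethyl methyl ether (MOMCl), COCCl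
Why: Williamson O-alkylation; MOM is stable to base and organometallics and is removed by acid without touching the prenyl groups.

**Step 5**
Reactants: 9 5-bromoresorcinol
Product: 10 1-bromo-3,5-bis(methoxymethoxy)benzene
Conditions: MOMCl (2.4 equiv), K2CO3, acetone, rt
Reagents that add atoms: chloromethyl methyl ether (MOMCl), COCCl
Why: Williamson O-alkylation of both phenols.

**Step 6**
Reactants: 8 1-[4-(methoxymethoxy)phenyl]ethanone; 10 1-bromo-3,5-bis(methoxymethoxy)benzene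
Product: 11 2-[3,5-bis(methoxymethoxy)phenyl]-1-[4-(methoxymethoxy)phenyl]ethanone
Conditions: Pd2(dba)3 (1 mol%), Xantphos (2.4 mol%), NaOtBu, THF, 70 °C (8 in slight excess)
Reagents that add atoms: none
Why: Pd-catalysed ketone α-arylation (Buchwald–Hartwig type), mono-selective with a wide-bite-angle ligand and excess ketone; it assembles the resveratrol-type C6–C2–C6 unit with the carbonyl next to the 4-oxyphenyl ring.

**Step 7**
Reactants: 12 4,6-dibromoresorcinol
Product: 13 1,5-dibromo-2,4-bis(methoxymethoxy)benzene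
Conditions: MOMCl (2.4 equiv), K2CO3, acetone, rt
Reagents that add atoms: chloromethyl methyl ether (MOMCl), COCCl
Why: Williamson O-alkylation; the symmetric dibromide is the B-ring linchpin (one Br for the C–C bond, one for the later aldehyde).

**Step 8**
Reactants: 11 2-[3,5-bis(methoxymethoxy)phenyl]-1-[4-(methoxymethoxy)phenyl]ethanone; 13 1,5-dibromo-2,4-bis(methoxymethoxy)benzene
Product: 14 rac-2-[5-bromo-2,4-bis(methoxymethoxy)phenyl]-2-[3,5-bis(methoxymethoxy)phenyl]-1-[4-(methoxymethoxy)phenyl]ethanone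
Conditions: Pd(OAc)2 (3 mol%), P(t-Bu)3·HBF4 (6 mol%), NaOtBu, toluene, 80 °C (13 in 3-fold excess, recovered)
Reagents that add atoms: none
Why: Second Pd-catalysed α-arylation gives the α,α-diaryl ketone (a quaternary third arylation is sterically blocked and excess dibromide suppresses double coupling); the new centre is racemic and deliberately labile for step 9.

**Step 9**
Reactants: 14 rac-2-[5-bromo-2,4-bis(methoxymethoxy)phenyl]-2-[3,5-bis(methoxymethoxy)phenyl]-1-[4-(methoxymethoxy)phenyl]ethanone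
Product: 15 (1R,2R)-2-[5-bromo-2,4-bis(methoxymethoxy)phenyl]-2-[3,5-bis(methoxymethoxy)phenyl]-1-[4-(methoxymethoxy)phenyl]ethan-1-ol
Conditions: trans-RuCl2[(S)-XylBINAP][(S)-DAIPEN] (0.5 mol%), KOtBu (20 mol%), H2 (10 atm), i-PrOH–THF, 25 °C
Reagents that add atoms: none
Why: Noyori asymmetric hydrogenation with dynamic kinetic resolution: KOtBu keeps the acidic α,α-diaryl C–H epimerising while the catalyst reduces one ketone face (carbinol R) and, by Felkin-type matching, only the (2R)-ketone, so C2 (future furan C3) is set as R; if the syn/anti preference is the reverse, the antipodal catalyst gives the C1 epimer with the same 2R centre, which serves equally.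

**Step 10**
Reactants: 15 (1R,2R)-2-[5-bromo-2,4-bis(methoxymethoxy)phenyl]-2-[3,5-bis(methoxymethoxy)phenyl]-1-[4-(methoxymethoxy)phenyl]ethan-1-ol
Product: 17 5-[(1R,2R)-1-[3,5-bis(methoxymethoxy)phenyl]-2-hydroxy-2-[4-(methoxymethoxy)phenyl]ethyl]-2,4-bis(methoxymethoxy)benzaldehyde, via dilithio alkoxide-aryllithium 16 (not isolated)
Conditions: n-BuLi (2.2 equiv), THF, −78 °C; DMF, −78 → 0 °C; aq NH4Cl
Reagents that add atoms: N,N-dimethylformamide, CN(C)C=O
Why: Alkoxide formation, then Br–Li exchange (faster than MOM-directed deprotonation at −78 °C) and Bouveault formylation; the diaryl-methine C–H is not acidic enough to be touched, so C2 is retained.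

**Step 11**
Reactants: 6 tert-butyl 3-[2-hydroxy-4,6-bis(methoxymethoxy)-3,5-bis(3-methylbut-2-enyl)phenyl]-3-oxopropanoate; 17 5-[(1R,2R)-1-[3,5-bis(methoxymethoxy)phenyl]-2-hydroxy-2-[4-(methoxymethoxy)phenyl]ethyl]-2,4-bis(methoxymethoxy)benzaldehyde
Product: 18 tert-butyl 2-({5-[(1R,2R)-1-[3,5-bis(methoxymethoxy)phenyl]-2-hydroxy-2-[4-(methoxymethoxy)phenyl]ethyl]-2,4-bis(methoxymethoxy)phenyl}methylidene)-3-[2-hydroxy-4,6-bis(methoxymethoxy)-3,5-bis(3-methylbut-2-enyl)phenyl]-3-oxopropanoate (E/Z mixture)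
Conditions: piperidine (20 mol%), AcOH (20 mol%), 4 Å MS, toluene, 25 °C
Reagents that add atoms: none
Why: Knoevenagel condensation; the bulky tert-butyl ester and the chelated phenol hold back uncatalysed ring closure, and the E/Z mixture is used as such.

**Step 12**
Reactants: 18 tert-butyl 2-({5-[(1R,2R)-1-[3,5-bis(methoxymethoxy)phenyl]-2-hydroxy-2-[4-(methoxymethoxy)phenyl]ethyl]-2,4-bis(methoxymethoxy)phenyl}methylidene)-3-[2-hydroxy-4,6-bis(methoxymethoxy)-3,5-bis(3-methylbut-2-enyl)phenyl]-3-oxopropanoate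
Product: 21 (2S)-2-[(2R,3R)-3-(3,5-dihydroxyphenyl)-6-hydroxy-2-(4-hydroxyphenyl)-2,3-dihydro-1-benzofuran-5-yl]-5,7-dihydroxy-6,8-bis(3-methylbut-2-enyl)chroman-4-one, via flavanone tert-butyl ester 19 (not isolated), via ring-D-closed flavanone acid 20 (not isolated)
Conditions: (i) epi-quinidine- or epi-quinine-derived 3,5-bis(CF3)phenyl thiourea (10 mol%, pseudo-enantiomer giving the 2S flavanone), toluene, −25 °C; (ii) same flask, 3 M aq HCl–MeOH–THF, 40 °C
Reagents that add atoms: none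
Why: Proposed new method: the bifunctional thiourea binds the alkylidene β-keto ester by double H-bonding while its quinuclidine delivers the A-ring phenol to one face in a 6-endo oxa-Michael addition that closes ring C and sets C2 as S (closest known reaction: cinchona-thiourea flavanone synthesis from alkylidene β-keto esters with in-situ acid decarboxylation), and the acid then cleaves the tert-butyl ester (CO2 loss from 20) and all MOM groups and ionises the p-oxybenzylic alcohol so that the B-ring 4-oxygen traps the cation to close ring D trans to the fixed C3 centre (thermodynamic SN1 etherification, as in acid cis→trans equilibration of 2,3-diaryl-dihydrobenzofurans).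

**Compound list**
1 | 2,4,6-trihydroxyacetophenone | CC(=O)c1c(O)cc(O)cc1O | starting material
2 | prenyl bromide | CC(C)=CCBr | starting material
3 | 1-[2,4,6-trihydroxy-3,5-bis(3-methylbut-2-enyl)phenyl]ethanone | CC(=O)c1c(O)c(CC=C(C)C)c(O)c(CC=C(C)C)c1O | intermediate
4 | 1-[2-hydroxy-4,6-bis(methoxymethoxy)-3,5-bis(3-methylbut-2-enyl)phenyl]ethanone | CC(=O)c1c(O)c(CC=C(C)C)c(OCOC)c(CC=C(C)C)c1OCOC | intermediate
5 | dilithium enolate-phenoxide of 4 | [Li+].[Li+].C=C([O-])c1c([O-])c(CC=C(C)C)c(OCOC)c(CC=C(C)C)c1OCOC | intermediate (not isolated)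
6 | tert-butyl 3-[2-hydroxy-4,6-bis(methoxymethoxy)-3,5-bis(3-methylbut-2-enyl)phenyl]-3-oxopropanoate | CC(C)(C)OC(=O)CC(=O)c1c(O)c(CC=C(C)C)c(OCOC)c(CC=C(C)C)c1OCOC | intermediate
7 | 4'-hydroxyacetophenone | CC(=O)c1ccc(O)cc1 | starting material
8 | 1-[4-(methoxymethoxy)phenyl]ethanone | CC(=O)c1ccc(OCOC)cc1 | intermediate
9 | 5-bromoresorcinol | Oc1cc(O)cc(Br)c1 | starting material
10 | 1-bromo-3,5-bis(methoxymethoxy)benzene | COCOc1cc(Br)cc(OCOC)c1 | intermediate
11 | 2-[3,5-bis(methoxymethoxy)phenyl]-1-[4-(methoxymethoxy)phenyl]ethanone | COCOc1ccc(cc1)C(=O)Cc1cc(OCOC)cc(OCOC)c1 | intermediate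
12 | 4,6-dibromoresorcinol | Oc1cc(O)c(Br)cc1Br | starting material
13 | 1,5-dibromo-2,4-bis(methoxymethoxy)benzene | COCOc1cc(OCOC)c(Br)cc1Br | intermediate
14 | rac-2-[5-bromo-2,4-bis(methoxymethoxy)phenyl]-2-[3,5-bis(methoxymethoxy)phenyl]-1-[4-(methoxymethoxy)phenyl]ethanone | COCOc1ccc(cc1)C(=O)C(c1cc(Br)c(OCOC)cc1OCOC)c1cc(OCOC)cc(OCOC)c1 | intermediate
15 | (1R,2R)-2-[5-bromo-2,4-bis(methoxymethoxy)phenyl]-2-[3,5-bis(methoxymethoxy)phenyl]-1-[4-(methoxymethoxy)phenyl]ethan-1-ol | COCOc1ccc(cc1)[C@H](O)[C@@H](c1cc(Br)c(OCOC)cc1OCOC)c1cc(OCOC)cc(OCOC)c1 | intermediate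
16 | dilithio alkoxide-aryllithium of 15 | COCOc1ccc(cc1)[C@H]([O-])[C@@H](c1cc([Li])c(OCOC)cc1OCOC)c1cc(OCOC)cc(OCOC)c1.[Li+] | intermediate (not isolated)
17 | 5-[(1R,2R)-1-[3,5-bis(methoxymethoxy)phenyl]-2-hydroxy-2-[4-(methoxymethoxy)phenyl]ethyl]-2,4-bis(methoxymethoxy)benzaldehyde | COCOc1ccc(cc1)[C@H](O)[C@@H](c1cc(C=O)c(OCOC)cc1OCOC)c1cc(OCOC)cc(OCOC)c1 | intermediate
18 | alkylidene β-keto ester (E/Z mixture, name as in step 11) | CC(C)(C)OC(=O)C(=Cc1cc([C@@H](c2cc(OCOC)cc(OCOC)c2)[C@@H](O)c2ccc(OCOC)cc2)c(OCOC)cc1OCOC)C(=O)c1c(O)c(CC=C(C)C)c(OCOC)c(CC=C(C)C)c1OCOC | intermediate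
19 | tert-butyl (2S)-2-{5-[(1R,2R)-1-[3,5-bis(methoxymethoxy)phenyl]-2-hydroxy-2-[4-(methoxymethoxy)phenyl]ethyl]-2,4-bis(methoxymethoxy)phenyl}-5,7-bis(methoxymethoxy)-6,8-bis(3-methylbut-2-enyl)-4-oxochromane-3-carboxylate (C3 epimers/enol) | CC(C)=CCc1c(OCOC)c(CC=C(C)C)c2c(c1OCOC)C(=O)C(C(=O)OC(C)(C)C)[C@@H](c1cc([C@@H](c3cc(OCOC)cc(OCOC)c3)[C@@H](O)c3ccc(OCOC)cc3)c(OCOC)cc1OCOC)O2 | intermediate (not isolated)
20 | (2S)-2-[(2R,3R)-3-(3,5-dihydroxyphenyl)-6-hydroxy-2-(4-hydroxyphenyl)-2,3-dihydro-1-benzofuran-5-yl]-5,7-dihydroxy-6,8-bis(3-methylbut-2-enyl)-4-oxochromane-3-carboxylic acid | CC(C)=CCc1c(O)c(CC=C(C)C)c2c(c1O)C(=O)C(C(=O)O)[C@@H](c1cc3c(cc1O)O[C@@H](c1ccc(O)cc1)[C@@H]3c1cc(O)cc(O)c1)O2 | intermediate (not isolated)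
21 | (2S)-2-[(2R,3R)-3-(3,5-dihydroxyphenyl)-6-hydroxy-2-(4-hydroxyphenyl)-2,3-dihydro-1-benzofuran-5-yl]-5,7-dihydroxy-6,8-bis(3-methylbut-2-enyl)chroman-4-one | CC(C)=CCc1c(O)c(CC=C(C)C)c2c(c1O)C(=O)C[C@@H](c1cc3c(cc1O)O[C@@H](c1ccc(O)cc1)[C@@H]3c1cc(O)cc(O)c1)O2 | target

**Totals**
Total step count: 12. Longest linear sequence: 7 steps (7 → 8 → 11 → 14 → 15 → 17 → 18 → 21; steps 4, 6, 8, 9, 10, 11, 12).

**Three steps most likely to fail, each with a fallback**

Step 12. The oxa-Michael addition may be slow or poorly face-selective on this hindered, electron-rich alkylidene. The acid stage may also cyclise prenyl/phenol pairs to chromans or erode C2 through the electron-rich benzylic C–O bond. The fallback sets C2 by intermolecular conjugate arylation instead of ring closure; it sets out from 15 and 4 and comes back at 21. Bromide 15 is borylated (B2pin2, Pd(dppf)Cl2, KOAc, dioxane, 90 °C) to the pinacol boronate (1R,2R)-2-[2,4-bis(methoxymethoxy)-5-(pinacolboryl)phenyl]-2-[3,5-bis(methoxymethoxy)phenyl]-1-[4-(methoxymethoxy)phenyl]ethan-1-ol F1. Ketone 4 is condensed with DMF dimethyl acetal (toluene, 100 °C, then silica gel) to the chromone 5,7-bis(methoxymethoxy)-6,8-bis(3-methylbut-2-enyl)-4H-chromen-4-one F2. Rh(I)/chiral-diene-catalysed 1,4-addition of F1 to F2 (Hayashi–Miyaura type, dioxane–water, 40 °C, ligand antipode chosen for 2S) gives the MOM-protected (2S)-flavanone F3 with the side chain still open. 3 M HCl–MeOH–THF at 40 °C then removes the MOM groups and closes ring D to give 21.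

Step 9. The triaryl ketone may reduce slowly or with poor syn/anti control, which would lower the ee at the diaryl-methine centre. The fallback sets that centre by nickel-catalysed enantioconvergent Negishi arylation instead of resolution; it sets out from 11 and 13 and comes back at 15. Ketone 11 is brominated through its enolate (LiHMDS, then NBS, THF, −78 °C) to rac-2-bromo-2-[3,5-bis(methoxymethoxy)phenyl]-1-[4-(methoxymethoxy)phenyl]ethanone F4. Dibromide 13 is converted by single Br/Mg exchange and transmetalation (i-PrMgCl·LiCl, −15 °C, then ZnCl2) into [5-bromo-2,4-bis(methoxymethoxy)phenyl]zinc chloride F5. NiCl2·glyme with a chiral Ph-pybox ligand (glyme–THF, −30 °C) couples racemic F4 with F5 to (2R)-2-[5-bromo-2,4-bis(methoxymethoxy)phenyl]-2-[3,5-bis(methoxymethoxy)phenyl]-1-[4-(methoxymethoxy)phenyl]ethanone F6. F6 is reduced at once under non-epimerising conditions (NaBH4, CeCl3, MeOH–THF, −78 °C) to 15 together with its C1 epimer, which is equally usable.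

Step 11. The hindered β-keto ester may condense sluggishly with the electron-rich aldehyde, or the product may cyclise without the catalyst during its formation and so lose C2 control. The fallback drops the ester activation; it sets out from 4 and 17 and comes back at 21. Claisen–Schmidt condensation of 4 with 17 (KOH, EtOH–THF, rt) gives the (E)-chalcone (E)-3-{5-[(1R,2R)-1-[3,5-bis(methoxymethoxy)phenyl]-2-hydroxy-2-[4-(methoxymethoxy)phenyl]ethyl]-2,4-bis(methoxymethoxy)phenyl}-1-[2-hydroxy-4,6-bis(methoxymethoxy)-3,5-bis(3-methylbut-2-enyl)phenyl]prop-2-en-1-one F7. 3 M HCl–MeOH–THF at 40 °C removes the MOM groups and closes both rings, giving 21 together with its C2 epimer (2R)-2-[(2R,3R)-3-(3,5-dihydroxyphenyl)-6-hydroxy-2-(4-hydroxyphenyl)-2,3-dihydro-1-benzofuran-5-yl]-5,7-dihydroxy-6,8-bis(3-methylbut-2-enyl)chroman-4-one F8 in about 1:1 ratio. The two are diastereomers and are separated by chromatography; F8 is recycled by NaOAc-mediated ring opening and re-closure (EtOH, 60 °C). This fallback gives no kinetic control at C2.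

**Further compounds**
F1 | step 12 | (1R,2R)-2-[2,4-bis(methoxymethoxy)-5-(4,4,5,5-tetramethyl-1,3,2-dioxaborolan-2-yl)phenyl]-2-[3,5-bis(methoxymethoxy)phenyl]-1-[4-(methoxymethoxy)phenyl]ethan-1-ol | COCOc1ccc(cc1)[C@H](O)[C@@H](c1cc(B2OC(C)(C)C(C)(C)O2)c(OCOC)cc1OCOC)c1cc(OCOC)cc(OCOC)c1
F2 | step 12 | 5,7-bis(methoxymethoxy)-6,8-bis(3-methylbut-2-enyl)-4H-chromen-4-one | CC(C)=CCc1c(OCOC)c(CC=C(C)C)c2occc(=O)c2c1OCOC
F3 | step 12 | (2S)-2-{5-[(1R,2R)-1-[3,5-bis(methoxymethoxy)phenyl]-2-hydroxy-2-[4-(methoxymethoxy)phenyl]ethyl]-2,4-bis(methoxymethoxy)phenyl}-5,7-bis(methoxymethoxy)-6,8-bis(3-methylbut-2-enyl)chroman-4-one | CC(C)=CCc1c(OCOC)c(CC=C(C)C)c2c(c1OCOC)C(=O)C[C@@H](c1cc([C@@H](c3cc(OCOC)cc(OCOC)c3)[C@@H](O)c3ccc(OCOC)cc3)c(OCOC)cc1OCOC)O2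
F4 | step 9 | rac-2-bromo-2-[3,5-bis(methoxymethoxy)phenyl]-1-[4-(methoxymethoxy)phenyl]ethanone | COCOc1ccc(cc1)C(=O)C(Br)c1cc(OCOC)cc(OCOC)c1
F5 | step 9 | [5-bromo-2,4-bis(methoxymethoxy)phenyl]zinc chloride | COCOc1cc(OCOC)c([Zn]Cl)cc1Br
F6 | step 9 | (2R)-2-[5-bromo-2,4-bis(methoxymethoxy)phenyl]-2-[3,5-bis(methoxymethoxy)phenyl]-1-[4-(methoxymethoxy)phenyl]ethanone | COCOc1ccc(cc1)C(=O)[C@@H](c1cc(Br)c(OCOC)cc1OCOC)c1cc(OCOC)cc(OCOC)c1
F7 | step 11 | (E)-3-{5-[(1R,2R)-1-[3,5-bis(methoxymethoxy)phenyl]-2-hydroxy-2-[4-(methoxymethoxy)phenyl]ethyl]-2,4-bis(methoxymethoxy)phenyl}-1-[2-hydroxy-4,6-bis(methoxymethoxy)-3,5-bis(3-methylbut-2-enyl)phenyl]prop-2-en-1-one | CC(C)=CCc1c(O)c(C(=O)/C=C/c2cc([C@@H](c3cc(OCOC)cc(OCOC)c3)[C@@H](O)c3ccc(OCOC)cc3)c(OCOC)cc2OCOC)c(OCOC)c(CC=C(C)C)c1OCOC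
F8 | step 11 | (2R)-2-[(2R,3R)-3-(3,5-dihydroxyphenyl)-6-hydroxy-2-(4-hydroxyphenyl)-2,3-dihydro-1-benzofuran-5-yl]-5,7-dihydroxy-6,8-bis(3-methylbut-2-enyl)chroman-4-one | CC(C)=CCc1c(O)c(CC=C(C)C)c2c(c1O)C(=O)C[C@H](c1cc3c(cc1O)O[C@@H](c1ccc(O)cc1)[C@@H]3c1cc(O)cc(O)c1)O2
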